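The target is numbered as an indenone: C1 carbonyl, C2 azulenyl, C3 methyl, C4 carbinol, C5–H, C6 azulenyl, C7 methyl. Its benzene ring (C3a, C4, C5, C6, C7, C7a) shares the C3a–C7a bond with the cyclopentenone ring and has its single hydrogen at C5. This pattern is taken apart into a 1,6-diyne (C3a≡C4 and C7a≡C7, linked through C1(=O)–C2=C3) and a terminal alkyne (C5≡C6). One rhodium-catalysed [2+2+2] cycloaddition forms C3a–C7a, C4–C5 and C6–C7, closes both rings and gives the target directly. The precursor is an acyclic Z-enediynone that already carries one guaiazulenyl group, the free tertiary carbinol and both methyl groups; its partner is 3-ethynylguaiazulene.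

Key step: step 9

Remark: the target as drawn has no stereocentre and no specified axis, so the two azulenyl–indenone bonds are treated as freely rotating and only the Z geometry of the acyclic alkene must be controlled; "guaiazulen-3-yl" stands for 3,8-dimethyl-5-(propan-2-yl)azulen-1-yl.

Step 1
Reactants: 1 methyl acetoacetate
Product: 2 methyl 2-diazo-3-oxobutanoate
Conditions: p-ABSA, Et3N, MeCN, 0 °C to rt
Reagents that add atoms: 4-acetamidobenzenesulfonyl azide (p-ABSA), CC(=O)Nc1ccc(cc1)S(=O)(=O)N=[N+]=[N-]
Why: Regitz diazo transfer, in which the amine-generated enolate of the β-keto ester attacks the terminal azide nitrogen and expels the sulfonamide.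

Step 2
Reactants: 2 methyl 2-diazo-3-oxobutanoate; 3 guaiazulene (1,4-dimethyl-7-(propan-2-yl)azulene)
Product: 4 methyl 2-(guaiazulen-3-yl)-3-oxobutanoate (racemic at the labile α-carbon; keto/enol mixture)
Conditions: Rh2(OAc)4 (2 mol%), CH2Cl2, 40 °C, 2 added slowly by syringe pump
Reagents that add atoms: none
Why: Formal aromatic C–H insertion of a rhodium carbenoid, in which the electrophilic carbenoid from 2 is attacked by C3, the only free nucleophilic position of the five-membered ring, and proton transfer restores the azulene, as is established for diazo esters with azulenes and indoles.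

Step 3
Reactants: 4 methyl 2-(guaiazulen-3-yl)-3-oxobutanoate
Product: 6 methyl (Z)-2-(guaiazulen-3-yl)-3-(trifluoromethylsulfonyloxy)but-2-enoate, via chelated sodium enolate 5 (not isolated)
Conditions: NaH, THF, 0 °C; then PhNTf2, 0 °C to rt
Reagents that add atoms: N-phenyl-bis(trifluoromethanesulfonimide) (PhNTf2), O=S(=O)(N(c1ccccc1)S(=O)(=O)C(F)(F)F)C(F)(F)F
Why: Chelation-controlled enol triflation of a β-keto ester, in which sodium bridges the ketone and ester oxygens in THF so that O-sulfonylation places the triflate cis to the ester (Z), and the mild triflating agent should leave the azulene untouched.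

Step 4
Reactants: 6 methyl (Z)-2-(guaiazulen-3-yl)-3-(trifluoromethylsulfonyloxy)but-2-enoate; 7 2-methylbut-3-yn-2-ol
Product: 8 methyl (Z)-2-(guaiazulen-3-yl)-6-hydroxy-3,6-dimethylhept-2-en-4-ynoate
Conditions: PdCl2(PPh3)2 (5 mol%), CuI (10 mol%), Et3N, THF, rt to 40 °C
Reagents that add atoms: none
Why: Sonogashira coupling, in which oxidative addition of the electron-poor vinyl triflate to zerovalent palladium and transmetalation from the copper acetylide proceed with retention of alkene geometry and tolerate the free tertiary alcohol.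

Step 5
Reactants: 8 methyl (Z)-2-(guaiazulen-3-yl)-6-hydroxy-3,6-dimethylhept-2-en-4-ynoate
Product: 9 (Z)-2-(guaiazulen-3-yl)-6-hydroxy-N-methoxy-N,3,6-trimethylhept-2-en-4-ynamide
Conditions: MeNH(OMe)·HCl, iPrMgCl (excess), THF, −20 to 0 °C
Reagents that add atoms: N,O-dimethylhydroxylamine hydrochloride, CNOC.Cl
Why: Weinreb amide formation by aminolysis of the ester with the chloromagnesium amide made in the flask, with one extra equivalent of base taken up by the tertiary alcohol and no pathway open for isomerisation of the tetrasubstituted alkene.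

Step 6
Reactants: 9 (Z)-2-(guaiazulen-3-yl)-6-hydroxy-N-methoxy-N,3,6-trimethylhept-2-en-4-ynamide; 10 prop-1-ynylmagnesium bromide
Product: 12 (Z)-5-(guaiazulen-3-yl)-9-hydroxy-6,9-dimethyldec-5-ene-2,7-diyn-4-one, via magnesium hemiaminal adduct 11 (not isolated)
Conditions: 10 (3 equiv), THF, 0 °C to rt; aq. NH4Cl
Reagents that add atoms: none
Why: Weinreb ketone synthesis, in which the first equivalent of 10 deprotonates the alcohol and the next adds to the amide to give the chelated adduct 11, which resists over-addition and releases the ynone only on quench.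

Step 7
Reactants: 3 guaiazulene
Product: 14 guaiazulene-3-carbaldehyde (3,8-dimethyl-5-(propan-2-yl)azulene-1-carbaldehyde), via iminium salt 13 (not isolated)
Conditions: POCl3, DMF, 0 °C to rt; then aq. NaOH
Reagents that add atoms: N,N-dimethylformamide, CN(C)C=O; water, O
Why: Vilsmeier–Haack formylation, in which the chloroiminium ion attacks the nucleophilic C3 position and alkaline hydrolysis of the iminium salt liberates the aldehyde.

Step 8
Reactants: 14 guaiazulene-3-carbaldehyde
Product: 15 3-ethynylguaiazulene (1-ethynyl-3,8-dimethyl-5-(propan-2-yl)azulene)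
Conditions: dimethyl (1-diazo-2-oxopropyl)phosphonate, K2CO3, MeOH/THF, rt; product used fresh under argon
Reagents that add atoms: dimethyl (1-diazo-2-oxopropyl)phosphonate, COP(=O)(OC)C(=[N+]=[N-])C(C)=O
Why: Seyferth–Gilbert homologation with the Ohira–Bestmann reagent, in which the diazomethylphosphonate anion adds to the aldehyde and loss of dimethyl phosphate and dinitrogen with a 1,2-hydrogen shift gives the terminal alkyne under conditions too mild to deprotonate the acidic C4-methyl group.

Step 9
Reactants: 12 (Z)-5-(guaiazulen-3-yl)-9-hydroxy-6,9-dimethyldec-5-ene-2,7-diyn-4-one; 15 3-ethynylguaiazulene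
Product: 16 2,6-bis(guaiazulen-3-yl)-4-(2-hydroxypropan-2-yl)-3,7-dimethyl-1H-inden-1-one (target)
Conditions: [Rh(cod)2]BF4 (10 mol%), rac-BINAP (10 mol%), pre-activated with H2, degassed CH2Cl2, rt to 40 °C; 15 (1.5 equiv) added slowly
Reagents that add atoms: none
Why: This is a formal [2+2+2] alkyne cyclotrimerisation of a tethered 1,6-diyne with a terminal alkyne, the reaction class that gives indanones and fluorenones from carbonyl-tethered diynes. The cationic monovalent rhodium–BINAP fragment binds both alkynes of 12, which the Z alkene holds on one side, and oxidative coupling joins C3a to C7a, so the cyclopentenone ring (C1–C2–C3–C3a–C7a) closes by a metal-templated five-membered closure inside a trivalent rhodacyclopentadiene bonded through C4 and C7. Alkyne 15 then coordinates and inserts, and C–C reductive elimination completes C6–C7 and C4–C5, so the six-membered ring closes by annulation of the two-carbon unit across the rhodacycle termini and emerges directly as the arene. No stereocentre is created, so racemic BINAP serves only as a supporting ligand. The selectivity needed is the orientation of the insertion: the quaternary carbinol carbon on C4 is far larger than the methyl group on C7, so the azulenyl-bearing alkyne carbon should bond to C7 and the CH terminus to C4. Slow addition of 15 to the catalyst and 12 should favour the cross-reaction over self-trimerisation of the alkyne, while the doubly substituted termini of 12 disfavour its own dimerisation.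

Compound list
1 | methyl acetoacetate | COC(=O)CC(C)=O | starting material
2 | methyl 2-diazo-3-oxobutanoate | COC(=O)C(=[N+]=[N-])C(C)=O | intermediate
3 | guaiazulene (1,4-dimethyl-7-(propan-2-yl)azulene) | c1cc(C)c2cc(C(C)C)ccc(C)c1-2 | starting material
4 | methyl 2-(guaiazulen-3-yl)-3-oxobutanoate (racemic) | COC(=O)C(C(C)=O)c1cc(C)c2cc(C(C)C)ccc(C)c1-2 | intermediate
5 | sodium (Z)-enolate of 4 (sodium bridging both oxygens) | COC(=O)/C(c1cc(C)c2cc(C(C)C)ccc(C)c1-2)=C([O-])/C.[Na+] | intermediate
6 | methyl (Z)-2-(guaiazulen-3-yl)-3-(trifluoromethylsulfonyloxy)but-2-enoate | COC(=O)/C(c1cc(C)c2cc(C(C)C)ccc(C)c1-2)=C(OS(=O)(=O)C(F)(F)F)/C | intermediate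
7 | 2-methylbut-3-yn-2-ol | C#CC(C)(C)O | starting material
8 | methyl (Z)-2-(guaiazulen-3-yl)-6-hydroxy-3,6-dimethylhept-2-en-4-ynoate | COC(=O)/C(c1cc(C)c2cc(C(C)C)ccc(C)c1-2)=C(C#CC(C)(C)O)/C | intermediate
9 | (Z)-2-(guaiazulen-3-yl)-6-hydroxy-N-methoxy-N,3,6-trimethylhept-2-en-4-ynamide | CON(C)C(=O)/C(c1cc(C)c2cc(C(C)C)ccc(C)c1-2)=C(C#CC(C)(C)O)/C | intermediate
10 | prop-1-ynylmagnesium bromide | CC#C[Mg]Br | starting material
11 | magnesium hemiaminal adduct of 9 and 10 (bis-bromomagnesium alkoxide, racemic at the new tetrahedral carbon) | CC#CC(O[Mg]Br)(N(C)OC)/C(c1cc(C)c2cc(C(C)C)ccc(C)c1-2)=C(C#CC(C)(C)O[Mg]Br)/C | intermediate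
12 | (Z)-5-(guaiazulen-3-yl)-9-hydroxy-6,9-dimethyldec-5-ene-2,7-diyn-4-one | CC#CC(=O)/C(c1cc(C)c2cc(C(C)C)ccc(C)c1-2)=C(C#CC(C)(C)O)/C | intermediate
13 | N,N-dimethyl-1-(guaiazulen-3-yl)methaniminium dichlorophosphate | C[N+](C)=Cc1cc(C)c2cc(C(C)C)ccc(C)c1-2.[O-]P(=O)(Cl)Cl | intermediate
14 | guaiazulene-3-carbaldehyde | O=Cc1cc(C)c2cc(C(C)C)ccc(C)c1-2 | intermediate
15 | 3-ethynylguaiazulene | C#Cc1cc(C)c2cc(C(C)C)ccc(C)c1-2 | intermediate
16 | 2,6-bis(guaiazulen-3-yl)-4-(2-hydroxypropan-2-yl)-3,7-dimethyl-1H-inden-1-one | CC1=C(c2cc(C)c3cc(C(C)C)ccc(C)c2-3)C(=O)c2c(C)c(-c3cc(C)c4cc(C(C)C)ccc(C)c3-4)cc(C(C)(C)O)c21 | target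

Total step count: 9. Longest linear sequence: 7 steps (steps 1 to 6, then step 9); the alkyne branch (steps 7 and 8) joins at step 9.

Steps most likely to fail

Step 9. The terminal alkyne may insert in the wrong orientation, the electron-rich alkyne may self-oligomerise, or the ketone oxygen may attack the rhodium-activated enyne alkyne (furan formation) faster than the cross-cyclotrimerisation. The fallback makes the third alkyne intramolecular through a temporary silicon tether; it sets out from 12 and 15 and returns at 16. Deprotonation of 15 with EtMgBr in THF and addition to excess Me2SiCl2 should give chloro[(guaiazulen-3-yl)ethynyl]dimethylsilane F1. Silylation of the tertiary alcohol of 12 with F1 (Et3N, catalytic DMAP, CH2Cl2) should give the tethered triyne silyl ether F2, whose alkynylsilane sits three atoms from the enyne alkyne. Cyclotrimerisation with RhCl(PPh3)3 in toluene at 60–80 °C should then give the silicon-bridged indenone F3, in which the tether dictates that silicon sits on C5 and the azulenyl group on C6. Bu4NF in wet THF/DMF at 60 °C should cleave the aryl–silicon and silicon–oxygen bonds (protodesilylation) and deliver 16.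

Step 2. The carbenoid may add to the seven-membered ring (cyclopropanation and ring enlargement) or dimerise instead of attacking the hindered C3 position. The fallback builds the same carbon framework by acylation chemistry; it sets out from 3 and returns at 4. Uncatalysed Friedel–Crafts acylation of 3 with oxalyl chloride (Et2O, 0 °C) should give (guaiazulen-3-yl)glyoxylyl chloride F4, which is quenched with MeOH/Et3N to methyl 2-(guaiazulen-3-yl)-2-oxoacetate F5. Ionic hydrogenation of the azulenyl ketone (Et3SiH, CF3CO2H, CH2Cl2, 0 °C) should give methyl 2-(guaiazulen-3-yl)acetate F6. Claisen-type C-acetylation (LiN(SiMe3)2, 2.2 equiv, THF, −78 °C, then acetyl chloride) should give 4.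

Step 5. Acyl substitution at the hindered, twisted ester carbonyl may stall, or the magnesium amide may add in a conjugate sense. The fallback replaces acyl substitution by a redox sequence; it sets out from 8 and returns at 12, bypassing 9. Reduction with iBu2AlH (CH2Cl2, −78 to 0 °C) should give (Z)-2-(guaiazulen-3-yl)-3,6-dimethylhept-2-en-4-yne-1,6-diol F7. Allylic oxidation with MnO2 (CH2Cl2, rt) should give (Z)-2-(guaiazulen-3-yl)-6-hydroxy-3,6-dimethylhept-2-en-4-ynal F8. Addition of 10 (THF, −78 to 0 °C) should give (Z)-5-(guaiazulen-3-yl)-6,9-dimethyldec-5-ene-2,7-diyne-4,9-diol F9, racemic at C4. A second MnO2 oxidation, selective for the secondary allylic-propargylic alcohol, should give 12.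

Further compounds
F1 | step 9 | chloro[(guaiazulen-3-yl)ethynyl]dimethylsilane | C[Si](C)(Cl)C#Cc1cc(C)c2cc(C(C)C)ccc(C)c1-2
F2 | step 9 | (Z)-5-(guaiazulen-3-yl)-9-{[(guaiazulen-3-yl)ethynyl]dimethylsilyloxy}-6,9-dimethyldec-5-ene-2,7-diyn-4-one | CC#CC(=O)/C(c1cc(C)c2cc(C(C)C)ccc(C)c1-2)=C(C#CC(C)(C)O[Si](C)(C)C#Cc1cc(C)c2cc(C(C)C)ccc(C)c1-2)/C
F3 | step 9 | 2,6-bis(guaiazulen-3-yl)-3,7-dimethyl-1H-inden-1-one with C4 and C5 bridged by C(CH3)2–O–Si(CH3)2 (fused 1,1,3,3-tetramethyl-1,3-dihydro-2,1-benzoxasilole) | CC1=C(c2cc(C)c3cc(C(C)C)ccc(C)c2-3)C(=O)c2c(C)c(-c3cc(C)c4cc(C(C)C)ccc(C)c3-4)c3c(c21)C(C)(C)O[Si]3(C)C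
F4 | step 2 | (guaiazulen-3-yl)glyoxylyl chloride | O=C(Cl)C(=O)c1cc(C)c2cc(C(C)C)ccc(C)c1-2
F5 | step 2 | methyl 2-(guaiazulen-3-yl)-2-oxoacetate | COC(=O)C(=O)c1cc(C)c2cc(C(C)C)ccc(C)c1-2
F6 | step 2 | methyl 2-(guaiazulen-3-yl)acetate | COC(=O)Cc1cc(C)c2cc(C(C)C)ccc(C)c1-2
F7 | step 5 | (Z)-2-(guaiazulen-3-yl)-3,6-dimethylhept-2-en-4-yne-1,6-diol | OC/C(c1cc(C)c2cc(C(C)C)ccc(C)c1-2)=C(C#CC(C)(C)O)/C
F8 | step 5 | (Z)-2-(guaiazulen-3-yl)-6-hydroxy-3,6-dimethylhept-2-en-4-ynal | O=C/C(c1cc(C)c2cc(C(C)C)ccc(C)c1-2)=C(C#CC(C)(C)O)/C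
F9 | step 5 | (Z)-5-(guaiazulen-3-yl)-6,9-dimethyldec-5-ene-2,7-diyne-4,9-diol (racemic at C4) | CC#CC(O)/C(c1cc(C)c2cc(C(C)C)ccc(C)c1-2)=C(C#CC(C)(C)O)/C
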